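The bicyclo[3.3.1]nonane is cut at the C1–C8 bond. C8, the gem-dimethyl carbon of ring B, sits next to bridgehead C1, the α-carbon of the C9 ketone; C9 and C4 form a masked cyclohexane-1,3-dione around the geranyl-bearing C5. A silyl-triflate-triggered opening of a tertiary epoxide by one enol ether of a symmetric 6,6-dialkyl-1,5-dimethoxycyclohexa-1,4-diene therefore closes ring B in one operation, desymmetrises the diene and sets C1 and C5 from the single epoxide stereocentre (future C7). The precursor is the Birch-derived diene carrying geranyl and an (R)-2,3-epoxy-3-methylbutyl chain on its doubly allylic carbon.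

Key step: step 6

Remark: atoms are numbered on the bicyclo[3.3.1]nonane core (C1 prenyl bridgehead, C2–C4 enolised dione carbons, C5 geranyl bridgehead, C7 prenyl methine, C8 gem-dimethyl carbon, C9 bridging ketone); "exo" at C7 means equatorial on the chair of ring B, turned away from ring A; the target is drawn as its C4-enol tautomer, which equilibrates with the C2-enol form.

Step 1
Reactants: 1 1,3-dimethoxybenzene
Product: 2 1,5-dimethoxycyclohexa-1,4-diene
Conditions: Li, NH3 (l), THF, t-BuOH, −78 °C to −33 °C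
Reagents that add atoms: none
Why: Birch reduction, in which the two methoxy groups direct protonation to C2 and C5 of the arene, so that the unconjugated bis-enol ether of cyclohexane-1,3-dione should result.

Step 2
Reactants: 2 1,5-dimethoxycyclohexa-1,4-diene; 3 geranyl bromide
Product: 5 6-geranyl-1,5-dimethoxycyclohexa-1,4-diene, via 6-lithio-1,5-dimethoxycyclohexa-1,4-diene 4 (not isolated)
Conditions: t-BuLi, THF, −78 °C; then 3, −78 °C to rt
Reagents that add atoms: none
Why: Deprotonation of the doubly allylic CH2 flanked by both enol ethers gives a pentadienyl-type anion that should be alkylated at its central carbon in an SN2 reaction with the allylic bromide.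

Step 3
Reactants: 6 3-methylbut-2-en-1-ol
Product: 7 (R)-(3,3-dimethyloxiran-2-yl)methanol
Conditions: Ti(OiPr)4 (5 mol %), D-(−)-diisopropyl tartrate (7.5 mol %), t-BuOOH (anhydrous), 4 Å molecular sieves, CH2Cl2, −20 °C; non-aqueous work-up
Reagents that add atoms: tert-butyl hydroperoxide, CC(C)(C)OO
Why: Katsuki–Sharpless asymmetric epoxidation of a primary allylic alcohol, in which the D-(−)-tartrate ligand directs oxygen delivery to the alkene face that gives the (R)-configured oxirane carbon.

Step 4
Reactants: 7 (R)-(3,3-dimethyloxiran-2-yl)methanol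
Product: 8 (S)-2-(bromomethyl)-3,3-dimethyloxirane
Conditions: CBr4, PPh3, CH2Cl2, 0 °C
Reagents that add atoms: carbon tetrabromide, BrC(Br)(Br)Br
Why: Appel reaction, which should convert the primary alcohol into the bromide under neutral conditions without touching the oxirane, the change of descriptor from R to S being only a matter of substituent priority.

Step 5
Reactants: 5 6-geranyl-1,5-dimethoxycyclohexa-1,4-diene; 8 (S)-2-(bromomethyl)-3,3-dimethyloxirane
Product: 10 6-geranyl-6-{[(2R)-3,3-dimethyloxiran-2-yl]methyl}-1,5-dimethoxycyclohexa-1,4-diene, via 6-geranyl-6-lithio-1,5-dimethoxycyclohexa-1,4-diene 9 (not isolated)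
Conditions: sec-BuLi, THF, −78 to −30 °C; then 8, −78 °C to rt
Reagents that add atoms: none
Why: A second deprotonation at the now tertiary doubly allylic carbon followed by SN2 displacement of the primary bromide (the distal oxirane carbon is tertiary and is not attacked) should give the diene, whose quaternary carbon is not stereogenic, with the oxirane stereocentre intact.

Step 6
Reactants: 10 6-geranyl-6-{[(2R)-3,3-dimethyloxiran-2-yl]methyl}-1,5-dimethoxycyclohexa-1,4-diene
Product: 13 (1S,5S,7R)-5-geranyl-7-hydroxy-4-methoxy-8,8-dimethylbicyclo[3.3.1]non-3-en-9-one, via bridged C7–O–C9 mixed methyl ketal 11 (not isolated), via C7 dimethylborinate 12 (not isolated)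
Conditions: TMSOTf (0.2 equiv), 2,6-di-tert-butyl-4-methylpyridine (0.3 equiv), CH2Cl2, −78 °C; then Me2BBr, −78 °C; aq. NaHCO3
Reagents that add atoms: none
Why: Silylation of the oxirane oxygen polarises the tertiary C8–O bond and the β-carbon of one enol ether (future C1) attacks C8 anti to the departing oxygen, giving a C7 silyl ether and a C9 methoxycarbenium ion, which is expected to be captured by the exo C7 oxygen as the bridged mixed ketal 11 with return of the silyl triflate; bromodimethylborane then cleaves this strained ketal at −78 °C (C9–O7 scission, loss of the O-methyl group as bromomethane), so that the C9 ketone and the C7 borinate 12, hydrolysed on work-up, should result. The closest known reaction type is the Lewis-acid-promoted epoxide-opening carbocyclisation of 6,6-dialkylated 1,5-dimethoxycyclohexa-1,4-dienes to bicyclo[3.3.1]nonanes, combined with the standard low-temperature cleavage of ketals by bromodialkylboranes. Ring B closes in a 6-endo mode with respect to the epoxide (both oxirane carbons end in the ring) and enol-endo with respect to the nucleophile, through a chair-like transition state. C5 is not stereogenic in 10, so the (R)-configured oxirane carbon alone decides which of the two diastereotopic enol ethers reacts: only in one chair can the C7–O bond lie equatorial and antiperiplanar to the forming C1–C8 bond, and this chair gives the (1S,5S) core with the C7 oxygen exo. The step needs opening at the tertiary oxirane carbon, secured by its two cation-stabilising methyl groups, and attack by an enol ether in preference to the geranyl alkenes, secured by the far higher nucleophilicity of the enol ethers and by the six-membered transition state. In the second stage the ketal must react before the C4 methyl enol ether, which the low temperature and the much lower basicity of a vinylic ether oxygen should secure.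

Step 7
Reactants: 13 (1S,5S,7R)-5-geranyl-7-hydroxy-4-methoxy-8,8-dimethylbicyclo[3.3.1]non-3-en-9-one
Product: 16 O-[(1S,5S,7R)-5-geranyl-4-methoxy-8,8-dimethyl-9-oxobicyclo[3.3.1]non-3-en-7-yl] S-methyl carbonodithioate, via sodium C7 alkoxide 14 (not isolated), via sodium C7 xanthate salt 15 (not isolated)
Conditions: NaH, imidazole (cat.), THF, 0 °C; CS2; then MeI, 0 °C to rt
Reagents that add atoms: carbon disulfide, S=C=S; iodomethane, CI
Why: Xanthate formation (alkoxide addition to CS2, then S-methylation) should be clean because the C9 ketone has no enolisable α-hydrogen (C1 is a bridgehead, C5 is quaternary) and the C7 stereocentre is not touched.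

Step 8
Reactants: 16 the C7 S-methyl xanthate
Product: 17 (1S,5S,7R)-7-allyl-5-geranyl-4-methoxy-8,8-dimethylbicyclo[3.3.1]non-3-en-9-one (allyl exo)
Conditions: allylSnBu3 (excess), AIBN, benzene, 80 °C
Reagents that add atoms: allyltributylstannane, C=CC[Sn](CCCC)(CCCC)CCCC
Why: Keck radical allylation, in which the stannyl radical fragments the xanthate to a secondary C7 radical that is trapped on its exo face because the endo face is shielded by ring A, so that C7 is set with the carbon substituent exo; an allyl group is transferred because a prenylstannane would deliver the reversed 1,1-dimethylallyl unit, and the bridgehead-bound geranyl chain cannot reach the radical.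

Step 9
Reactants: 17 (1S,5S,7R)-7-allyl-5-geranyl-4-methoxy-8,8-dimethylbicyclo[3.3.1]non-3-en-9-one
Product: 18 (1R,5S,7R)-7-allyl-5-geranyl-4-methoxy-8,8-dimethylbicyclo[3.3.1]non-3-ene-2,9-dione
Conditions: t-BuOOH (anhydrous, decane), PhI(OAc)2, K2CO3 (0.5 equiv), EtOAc, −20 °C
Reagents that add atoms: tert-butyl hydroperoxide, CC(C)(C)OO
Why: Radical allylic oxidation, in which tert-butylperoxy radicals abstract a C2 hydrogen activated by the electron-rich enol ether and the resulting allylic peroxide collapses by Kornblum–DeLaMare elimination to the vinylogous ester, no stereocentre being changed in space (the C1 descriptor changes by priority only).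

Step 10
Reactants: 18 (1R,5S,7R)-7-allyl-5-geranyl-4-methoxy-8,8-dimethylbicyclo[3.3.1]non-3-ene-2,9-dione
Product: 19 (1R,5S,7R)-5-geranyl-4-methoxy-8,8-dimethyl-7-prenylbicyclo[3.3.1]non-3-ene-2,9-dione (prenyl exo)
Conditions: second-generation Grubbs catalyst RuCl2(=CHPh)(PCy3)(H2IMes) (5 mol %), 2-methylbut-2-ene/CH2Cl2, 40 °C
Reagents that add atoms: 2-methylbut-2-ene, CC=C(C)C
Why: Olefin cross-metathesis, in which the monosubstituted allyl alkene should react far faster than the trisubstituted geranyl alkenes or the electron-poor vinylogous ester, while ring closure between the exo allyl group and the geranyl chain is geometrically out of reach.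

Step 11
Reactants: 19 (1R,5S,7R)-5-geranyl-4-methoxy-8,8-dimethyl-7-prenylbicyclo[3.3.1]non-3-ene-2,9-dione
Product: 21 (1S,5S,7R)-5-geranyl-4-methoxy-8,8-dimethyl-7-prenyl-3-(trimethylsilyl)bicyclo[3.3.1]non-3-ene-2,9-dione, via C3-lithio vinylogous ester 20 (not isolated)
Conditions: lithium 2,2,6,6-tetramethylpiperidide (LiTMP), TMSCl (present from the start), THF, −78 °C
Reagents that add atoms: chlorotrimethylsilane, C[Si](C)(C)Cl
Why: Directed vinylic deprotonation at C3 with in situ silyl quench, which is kinetically preferred over removal of the hindered C1 bridgehead hydrogen and blocks C3 for the next step.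

Step 12
Reactants: 21 the C3-silylated vinylogous ester; 22 prenyl bromide (1-bromo-3-methylbut-2-ene)
Product: 24 (1S,5S,7R)-5-geranyl-4-methoxy-8,8-dimethyl-1,7-diprenyl-3-(trimethylsilyl)bicyclo[3.3.1]non-3-ene-2,9-dione, via C1-lithio bridgehead carbanion 23 (not isolated)
Conditions: LiTMP (excess), THF, −78 to −40 °C; then 22, −78 to 0 °C
Reagents that add atoms: none
Why: Bridgehead deprotonation and SN2 alkylation at C1, now the only acidic site and flanked by the C2 and C9 carbonyl groups, with the configuration held by the bicyclic frame so that substitution occurs with retention.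

Step 13
Reactants: 24 the C1-prenylated, C3-silylated vinylogous ester
Product: 25 (1R,5S,7R)-5-geranyl-4-methoxy-8,8-dimethyl-1,7-diprenylbicyclo[3.3.1]non-3-ene-2,9-dione
Conditions: TBAF, wet THF, 0 °C
Reagents that add atoms: none
Why: Fluoride-induced protodesilylation of an α-silyl enone, which should be easy because the departing vinyl carbanion is stabilised by the C2 carbonyl group.

Step 14
Reactants: 26 3,4-dihydroxybenzoic acid
Product: 27 tert-butyldimethylsilyl 3,4-bis(tert-butyldimethylsilyloxy)benzoate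
Conditions: TBSCl (3.5 equiv), imidazole, DMF, rt
Reagents that add atoms: tert-butyl(chloro)dimethylsilane, CC(C)(C)[Si](C)(C)Cl
Why: Exhaustive silylation of both phenols and the acid under standard imidazole-promoted conditions.

Step 15
Reactants: 27 tert-butyldimethylsilyl 3,4-bis(tert-butyldimethylsilyloxy)benzoate
Product: 28 3,4-bis(tert-butyldimethylsilyloxy)benzoyl chloride
Conditions: (COCl)2, DMF (cat.), CH2Cl2, 0 °C to rt
Reagents that add atoms: oxalyl chloride, O=C(Cl)C(=O)Cl
Why: Vilsmeier-type chlorination of a silyl ester, which gives the acid chloride without free HCl and should leave the aryl silyl ethers intact.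

Step 16
Reactants: 25 (1R,5S,7R)-5-geranyl-4-methoxy-8,8-dimethyl-1,7-diprenylbicyclo[3.3.1]non-3-ene-2,9-dione; 28 3,4-bis(tert-butyldimethylsilyloxy)benzoyl chloride
Product: 30 (1S,5S,7R)-3-[3,4-bis(tert-butyldimethylsilyloxy)benzoyl]-5-geranyl-4-methoxy-8,8-dimethyl-1,7-diprenylbicyclo[3.3.1]non-3-ene-2,9-dione, via C3-lithio vinylogous ester 29 (not isolated)
Conditions: LiTMP, THF, −78 °C; then 28, −78 to −40 °C
Reagents that add atoms: none
Why: Vinylic lithiation at C3 (C1 is now quaternary) followed by C-acylation with the acid chloride, a standard way to place the 3-acyl group on bicyclic vinylogous esters of this class.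

Step 17
Reactants: 30 the silyl-protected 3-aroyl vinylogous methyl ester
Product: 31 (1S,5S,7R)-3-(3,4-dihydroxybenzoyl)-5-geranyl-4-hydroxy-8,8-dimethyl-1,7-diprenylbicyclo[3.3.1]non-3-ene-2,9-dione (CNP0160101.3)
Conditions: LiOH·H2O, 1,4-dioxane/H2O (degassed), 90 °C, Ar; then 1 M HCl to pH 4, 0 °C
Reagents that add atoms: lithium hydroxide, [Li+].[OH-]
Why: Hydroxide cleaves both aryl silyl ethers at silicon and replaces the C4 methoxy group by addition–elimination on the vinylogous ester, and mild acidification under argon should release the enolised triketone without acid-induced cyclisation onto the prenyl groups or oxidation of the catechol.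

Compound list
1 | 1,3-dimethoxybenzene | COc1cccc(OC)c1 | starting material
2 | 1,5-dimethoxycyclohexa-1,4-diene | COC1=CCC=C(OC)C1 | intermediate
3 | geranyl bromide, (2E)-1-bromo-3,7-dimethylocta-2,6-diene | CC(C)=CCC/C(C)=C/CBr | starting material
4 | 6-lithio-1,5-dimethoxycyclohexa-1,4-diene | [Li]C1C(OC)=CCC=C1OC | intermediate
5 | 6-[(2E)-3,7-dimethylocta-2,6-dienyl]-1,5-dimethoxycyclohexa-1,4-diene | COC1=CCC=C(OC)C1C/C=C(\C)CCC=C(C)C | intermediate
6 | 3-methylbut-2-en-1-ol | CC(C)=CCO | starting material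
7 | (R)-(3,3-dimethyloxiran-2-yl)methanol | OC[C@H]1OC1(C)C | intermediate
8 | (S)-2-(bromomethyl)-3,3-dimethyloxirane | BrC[C@H]1OC1(C)C | intermediate
9 | 6-geranyl-6-lithio-1,5-dimethoxycyclohexa-1,4-diene | [Li]C1(C/C=C(\C)CCC=C(C)C)C(OC)=CCC=C1OC | intermediate
10 | 6-geranyl-6-{[(2R)-3,3-dimethyloxiran-2-yl]methyl}-1,5-dimethoxycyclohexa-1,4-diene | COC1=CCC=C(OC)C1(C/C=C(\C)CCC=C(C)C)C[C@H]2OC2(C)C | intermediate
11 | bridged mixed ketal: 5-geranyl-4,9-dimethoxy-8,8-dimethyl-7,9-epoxybicyclo[3.3.1]non-3-ene, oxygen bridge from C7 to C9, core configured as in 13 | CC(C)=CCC/C(C)=C/C[C@]12C[C@H]3O[C@]2(OC)[C@@H](CC=C1OC)C3(C)C | intermediate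
12 | C7 dimethylborinate of 13 | CC(C)=CCC/C(C)=C/C[C@]12C[C@@H](OB(C)C)C(C)(C)[C@H](CC=C1OC)C2=O | intermediate
13 | (1S,5S,7R)-5-geranyl-7-hydroxy-4-methoxy-8,8-dimethylbicyclo[3.3.1]non-3-en-9-one, hydroxyl exo | CC(C)=CCC/C(C)=C/C[C@]12C[C@@H](O)C(C)(C)[C@H](CC=C1OC)C2=O | intermediate
14 | sodium C7 alkoxide of 13 | CC(C)=CCC/C(C)=C/C[C@]12C[C@@H]([O-])C(C)(C)[C@H](CC=C1OC)C2=O.[Na+] | intermediate
15 | sodium O-(C7) carbonodithioate of 13 | CC(C)=CCC/C(C)=C/C[C@]12C[C@@H](OC(=S)[S-])C(C)(C)[C@H](CC=C1OC)C2=O.[Na+] | intermediate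
16 | O-[(1S,5S,7R)-5-geranyl-4-methoxy-8,8-dimethyl-9-oxobicyclo[3.3.1]non-3-en-7-yl] S-methyl carbonodithioate | CC(C)=CCC/C(C)=C/C[C@]12C[C@@H](OC(=S)SC)C(C)(C)[C@H](CC=C1OC)C2=O | intermediate
17 | (1S,5S,7R)-7-allyl-5-geranyl-4-methoxy-8,8-dimethylbicyclo[3.3.1]non-3-en-9-one, allyl exo | CC(C)=CCC/C(C)=C/C[C@]12C[C@@H](CC=C)C(C)(C)[C@H](CC=C1OC)C2=O | intermediate
18 | (1R,5S,7R)-7-allyl-5-geranyl-4-methoxy-8,8-dimethylbicyclo[3.3.1]non-3-ene-2,9-dione | CC(C)=CCC/C(C)=C/C[C@]12C[C@@H](CC=C)C(C)(C)[C@H](C(=O)C=C1OC)C2=O | intermediate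
19 | (1R,5S,7R)-5-geranyl-4-methoxy-8,8-dimethyl-7-prenylbicyclo[3.3.1]non-3-ene-2,9-dione | CC(C)=CCC/C(C)=C/C[C@]12C[C@@H](CC=C(C)C)C(C)(C)[C@H](C(=O)C=C1OC)C2=O | intermediate
20 | C3-lithio derivative of 19 | CC(C)=CCC/C(C)=C/C[C@]12C[C@@H](CC=C(C)C)C(C)(C)[C@H](C(=O)C([Li])=C1OC)C2=O | intermediate
21 | (1S,5S,7R)-5-geranyl-4-methoxy-8,8-dimethyl-7-prenyl-3-(trimethylsilyl)bicyclo[3.3.1]non-3-ene-2,9-dione | CC(C)=CCC/C(C)=C/C[C@]12C[C@@H](CC=C(C)C)C(C)(C)[C@H](C(=O)C([Si](C)(C)C)=C1OC)C2=O | intermediate
22 | prenyl bromide, 1-bromo-3-methylbut-2-ene | CC(C)=CCBr | starting material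
23 | C1-lithio derivative of 21 | CC(C)=CCC/C(C)=C/C[C@]12C[C@@H](CC=C(C)C)C(C)(C)[C@]([Li])(C(=O)C([Si](C)(C)C)=C1OC)C2=O | intermediate
24 | (1S,5S,7R)-5-geranyl-4-methoxy-8,8-dimethyl-1,7-diprenyl-3-(trimethylsilyl)bicyclo[3.3.1]non-3-ene-2,9-dione | CC(C)=CCC/C(C)=C/C[C@]12C[C@@H](CC=C(C)C)C(C)(C)[C@](CC=C(C)C)(C(=O)C([Si](C)(C)C)=C1OC)C2=O | intermediate
25 | (1R,5S,7R)-5-geranyl-4-methoxy-8,8-dimethyl-1,7-diprenylbicyclo[3.3.1]non-3-ene-2,9-dione | CC(C)=CCC/C(C)=C/C[C@]12C[C@@H](CC=C(C)C)C(C)(C)[C@](CC=C(C)C)(C(=O)C=C1OC)C2=O | intermediate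
26 | 3,4-dihydroxybenzoic acid | O=C(O)c1ccc(O)c(O)c1 | starting material
27 | tert-butyldimethylsilyl 3,4-bis(tert-butyldimethylsilyloxy)benzoate | CC(C)(C)[Si](C)(C)OC(=O)c1ccc(O[Si](C)(C)C(C)(C)C)c(O[Si](C)(C)C(C)(C)C)c1 | intermediate
28 | 3,4-bis(tert-butyldimethylsilyloxy)benzoyl chloride | O=C(Cl)c1ccc(O[Si](C)(C)C(C)(C)C)c(O[Si](C)(C)C(C)(C)C)c1 | intermediate
29 | C3-lithio derivative of 25 | CC(C)=CCC/C(C)=C/C[C@]12C[C@@H](CC=C(C)C)C(C)(C)[C@](CC=C(C)C)(C(=O)C([Li])=C1OC)C2=O | intermediate
30 | (1S,5S,7R)-3-[3,4-bis(tert-butyldimethylsilyloxy)benzoyl]-5-geranyl-4-methoxy-8,8-dimethyl-1,7-diprenylbicyclo[3.3.1]non-3-ene-2,9-dione | CC(C)=CCC/C(C)=C/C[C@]12C[C@@H](CC=C(C)C)C(C)(C)[C@](CC=C(C)C)(C(=O)C(C(=O)c3ccc(O[Si](C)(C)C(C)(C)C)c(O[Si](C)(C)C(C)(C)C)c3)=C1OC)C2=O | intermediate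
31 | (1S,5S,7R)-3-(3,4-dihydroxybenzoyl)-5-[(2E)-3,7-dimethylocta-2,6-dienyl]-4-hydroxy-8,8-dimethyl-1,7-bis(3-methylbut-2-enyl)bicyclo[3.3.1]non-3-ene-2,9-dione | CC(C)=CCC/C(C)=C/C[C@]12C[C@@H](CC=C(C)C)C(C)(C)[C@](CC=C(C)C)(C(=O)C(C(=O)c3ccc(O)c(O)c3)=C1O)C2=O | target

Total step count: 17 steps.
Longest linear sequence: 13 steps (steps 1, 2, 5–13, 16, 17).

Steps most likely to fail

Step 6. The carbon–carbon bond formation rests on close analogy, but the second stage may go wrong: the boron reagent may also strip or protonate the C4 methyl enol ether, or the bridged ketal may open incompletely. The fallback sets out from 10. Only the silyl triflate stage is run and the bridged mixed ketal 11 is isolated. Radical allylic oxidation at C2 (t-BuOOH, PhI(OAc)2, K2CO3) should then give the bridged-ketal vinylogous ester F1. Its ketal is opened with Me2BBr at −78 °C only at this point, when ring A is a robust β-methoxy enone, to give the C7-hydroxy vinylogous ester F2. NaH, CS2 and MeI convert this into the C7 xanthate F3, and Keck allylation of F3 (allylSnBu3, AIBN) comes back to the route at 18.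

Step 9. Hydrogen abstraction may also occur at the allylic positions of the geranyl and allyl groups, or the allylic radical may be oxygenated at C4 and not at C2. The fallback sets out from 17 and builds the C2 oxygen by ionic chemistry:
- mild hydrolysis of the enol ether (oxalic acid, wet THF) to the 4,9-dione F4;
- dehydrogenation with 2-iodoxybenzoic acid (DMSO/toluene, 70 °C) to the 2-ene-4,9-dione F5;
- nucleophilic epoxidation (t-BuOOH, DBU) from the face of ring A turned away from ring B, to the epoxy ketone F6;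
- isomerisation of the epoxy ketone with zerovalent palladium, Pd(PPh3)4 and 1,2-bis(diphenylphosphino)ethane in toluene at 80 °C, to the enolised 2,4,9-trione F7;
- O-methylation with trimethylsilyldiazomethane, which returns to the route at 18 after separation from the C2-O-methyl regioisomer F8.

Step 12. The hindered bridgehead carbanion next to the gem-dimethyl carbon may alkylate sluggishly, attack the tertiary end of the allylic bromide, or be reprotonated. The fallback sets out from 21. The same lithiation is quenched with iodine, a small electrophile, to give the C1 bridgehead iodide F9. Radical allylation of the bridgehead radical (allylSnBu3, AIBN, benzene, 80 °C) gives the C1-allyl compound F10, and cross-metathesis with 2-methylbut-2-ene (second-generation Grubbs catalyst) comes back to the route at 24.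

Further compounds
F1 | step 6 | bridged-ketal vinylogous ester: 5-geranyl-4,9-dimethoxy-8,8-dimethyl-7,9-epoxybicyclo[3.3.1]non-3-en-2-one, core configured as in 11 | CC(C)=CCC/C(C)=C/C[C@]12C[C@H]3O[C@]2(OC)[C@@H](C(=O)C=C1OC)C3(C)C
F2 | step 6 | 5-geranyl-7-exo-hydroxy-4-methoxy-8,8-dimethylbicyclo[3.3.1]non-3-ene-2,9-dione, core configured as in 13 | CC(C)=CCC/C(C)=C/C[C@]12C[C@@H](O)C(C)(C)[C@H](C(=O)C=C1OC)C2=O
F3 | step 6 | C7 S-methyl xanthate of F2 | CC(C)=CCC/C(C)=C/C[C@]12C[C@@H](OC(=S)SC)C(C)(C)[C@H](C(=O)C=C1OC)C2=O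
F4 | step 9 | 7-exo-allyl-5-geranyl-8,8-dimethylbicyclo[3.3.1]nonane-4,9-dione, core configured as in 17 | CC(C)=CCC/C(C)=C/C[C@]12C[C@@H](CC=C)C(C)(C)[C@H](CCC1=O)C2=O
F5 | step 9 | 7-exo-allyl-5-geranyl-8,8-dimethylbicyclo[3.3.1]non-2-ene-4,9-dione | CC(C)=CCC/C(C)=C/C[C@]12C[C@@H](CC=C)C(C)(C)[C@H](C=CC1=O)C2=O
F6 | step 9 | 7-exo-allyl-2,3-epoxy-5-geranyl-8,8-dimethylbicyclo[3.3.1]nonane-4,9-dione, oxirane on the face of ring A turned away from ring B | CC(C)=CCC/C(C)=C/C[C@]12C[C@@H](CC=C)C(C)(C)[C@H]([C@H]3O[C@H]3C1=O)C2=O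
F7 | step 9 | 7-exo-allyl-5-geranyl-4-hydroxy-8,8-dimethylbicyclo[3.3.1]non-3-ene-2,9-dione (enolised 2,4,9-trione) | CC(C)=CCC/C(C)=C/C[C@]12C[C@@H](CC=C)C(C)(C)[C@H](C(=O)C=C1O)C2=O
F8 | step 9 | 7-exo-allyl-5-geranyl-2-methoxy-8,8-dimethylbicyclo[3.3.1]non-2-ene-4,9-dione (regioisomer of 18) | CC(C)=CCC/C(C)=C/C[C@]12C[C@@H](CC=C)C(C)(C)[C@H](C(OC)=CC1=O)C2=O
F9 | step 12 | 5-geranyl-1-iodo-4-methoxy-8,8-dimethyl-7-exo-prenyl-3-(trimethylsilyl)bicyclo[3.3.1]non-3-ene-2,9-dione, iodine in the place of the C1 hydrogen of 21 | CC(C)=CCC/C(C)=C/C[C@]12C[C@@H](CC=C(C)C)C(C)(C)[C@](I)(C(=O)C([Si](C)(C)C)=C1OC)C2=O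
F10 | step 12 | 1-allyl-5-geranyl-4-methoxy-8,8-dimethyl-7-exo-prenyl-3-(trimethylsilyl)bicyclo[3.3.1]non-3-ene-2,9-dione | CC(C)=CCC/C(C)=C/C[C@]12C[C@@H](CC=C(C)C)C(C)(C)[C@](CC=C)(C(=O)C([Si](C)(C)C)=C1OC)C2=O
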